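Locants used throughout: oxolane O1, C2, C3, C4, C5; C7 is the carbinol carbon on C3; C7' is the benzylic methylene on C4.

## Analysis of the target

Target 16 is a 3,4-disubstituted oxolane lignan. The ring O1–C2–C3–C4–C5 has unsubstituted methylenes at C2 and C5. C4 carries a 4-hydroxy-3-methoxybenzyl group through C7', and C3 carries the secondary carbinol C7, to which the second 4-hydroxy-3-methoxyphenyl ring is bound. There are three contiguous stereocentres, (3R), (4R) and (7R). The two ring substituents are trans, and C7 lies outside the ring, so its configuration relative to C3 has to be imposed by a reagent. The sensitive functions are the two free phenols and the benzylic alcohol at C7, which sits para to an oxygen substituent. Under acid it ionises to a quinone-methide-like cation (epimerisation, Friedel–Crafts closure onto the other arene), and under hydrogenation conditions its C–O bond can be cleaved. The synthesis is hard because the finished ring has no functional group other than its ether oxygen, so every activating group used to build it must disappear, and because the two arenes are identical while their benzylic carbons differ (CH2 against CHOH), which rules out a symmetric dimerisation. The strategy rests on reading the ring as two three-atom units. O1–C2–C3 is the backbone of an alkoxide adduct of a methylenemalonate (C3 is the malonate carbon, C7 one of its ester carbons). C5–C4–C7' is a propargyl unit (C5 the OCH2 carbon, C4 and C7' the alkyne carbons) capped at its terminus by the arene. Ring, benzylic carbon and one arene thus map onto three achiral pieces, and all stereochemistry is introduced afterwards.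

## Retrosynthetic reasoning

**16 from 15.** The two phenols are unmasked last by cleaving the two O–CH2Ph bonds of bis-benzyl ether 15. Benzyl is chosen because it survives alkoxides, organolithium reagents, hot chloride in DMSO and a homogeneous hydrogenation, and because it leaves under neutral conditions. Acid-labile groups are excluded by the ionisable C7 alcohol.

**15 from 14.** The C7–H bond is cut, leading back to aryl ketone 14. A ketone at C7 lets the exocyclic stereocentre be set by a chiral reduction catalyst instead of by the weak bias of the ring. The forward reduction must differentiate an aryl group from an α-branched alkyl group.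

**14 from 12 and 13.** The C7–aryl bond is cut between the Weinreb amide 12 and aryllithium 13. This bond is chosen because it joins the second arene to a carbonyl carbon already present on C3, and because 13 comes from the same aryl iodide 2 that supplies the first arene. The forward reaction must stop at the ketone, which the chelated tetrahedral adduct of a Weinreb amide ensures.

**12 from 11, and 11 from 9 through 10.** Amide 12 is the aminolysis product of trans ester 11. Ester 11 is traced to geminal diester 9 by adding back a second ethoxycarbonyl group on C3. That group is a traceless activator: it made C3 a soft carbon nucleophile for ring closure and is lost once the ring exists. Its loss creates the C3 stereocentre, first mainly as the cis ester 10 and, after base equilibration, as the trans ester 11. C3 is thus set under thermodynamic control by C4.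

**9 from 8.** The C4–H and C7'–H bonds are removed to give the exocyclic benzylidene 8. Compound 8 is achiral, so a chiral hydrogenation catalyst alone decides the configuration of C4. The gain is that the first stereocentre is created on a rigid trisubstituted alkene of a single geometry.

**8 from 7 and 2; 7 from 6 and 4.** This is the key disconnection. Three bonds are cut: C7'–aryl, C3–C4 and O1–C2. Cutting C7'–aryl and C3–C4 together corresponds to an anti addition of a carbon nucleophile and an aryl group across an alkyne, which leads to malonate enolate 7 and aryl iodide 2. Cutting O1–C2 in 7 is a retro-oxa-Michael step to alkoxide 6 and methylenemalonate 4. These cuts are preferred over any that keep the ring intact because they reduce a ring with two side chains to three achiral, trivially accessible components. The forward reaction has to perform conjugate addition, 5-exo ring closure and aryl transfer in that order in one flask.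

**6 from 5, 4 from 3, 2 from 1.** Alkoxide 6 is the sodium salt of propargyl alcohol 5. Acceptor 4 is the methylenation product of diethyl malonate 3. Iodide 2 is the benzyl ether of 4-iodo-2-methoxyphenol 1. These are one-step operations, so the risk of the route sits in the key step.

## Alternatives that were turned down

**Alternative 1:** photocycloaddition on an intact ring.
- **Disconnection:** The C3–C7 and C4–C7' bonds are cut together. The oxolane is bought as 2,5-dihydrofuran A3, and the two carbons arrive as C6 and C5 of a spirocyclic 6-aryl-1,3-dioxin-4-one A1 whose acetal carbon comes from menthone A2, with the enantiomer chosen for the required configuration at C4.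
- **Forward key step:** Irradiation adds the enone alkene of A1 across A3 to give the cis-fused cyclobutane photoadduct A4. Acetal cleavage and retro-aldol opening of the cyclobutane bond that came from the dioxinone (the de Mayo sequence) then leave an aroyl group on C3 and an acetic acid chain on C4 (keto acid A5).
- **For:** The ring needs no construction. The alkene of A3 is symmetric, so regiochemistry is no issue. Both ring-to-side-chain bonds form at once. The auxiliary fixes the absolute configuration of C4 in the bond-forming event itself. On this last point it is stronger than the chosen route, which needs a separate asymmetric hydrogenation.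
- **Against:** The cis ring fusion delivers the cis 3,4-relationship, so C3 must be epimerised after fragmentation. C7' arrives as the methylene of a carboxylic acid, so the second arene has to be attached by a decarboxylative cross-coupling of a primary alkyl fragment. The auxiliary must be made and its spiro diastereomers separated. Face selection by remote alkyl groups of the acetal is structurally weak. Photochemistry at preparative scale requires dilute solutions.
- **Comparison:** The count comes to roughly eleven or twelve steps. The chosen strategy forms the same two ring-to-side-chain connections and the C7'–aryl bond in one thermal step from achiral pieces, with a catalyst in place of a stoichiometric auxiliary.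

**Alternative 2:** Prins closure with capture of the benzylic cation.
- **Disconnection:** C2–C3 and the C7–O bond are cut. C2 arrives as formaldehyde A7, and the substrate is the enantioenriched homoallylic alcohol A6, an E-styrene with a mesylated phenol on the other arene.
- **Forward key step:** Under trifluoroacetic acid A8, A6 and A7 form an oxocarbenium ion. Its carbon is attacked by the styrene carbon nearer the stereocentre, which closes the oxolane and leaves a cation at C7. The conjugate base of A8 traps the cation, and hydrolysis on work-up gives the alcohol A9.
- **For:** It is the shortest plan from the cyclisation onwards: ring, C3 and C7 are created in one step from one stereocentre and a one-carbon unit. On step economy after the ring-forming event it is stronger than the chosen route.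
- **Against:** The cation at C7 is stabilised by a para alkoxy group and is long-lived, so its capture need not be stereospecific. The product can ionise again under the same acid. A 2-oxonia-Cope shift of the oxocarbenium ion can scramble the C4 stereocentre. The second arene must be deactivated (hence the mesylate) to prevent Friedel–Crafts closure, which forces two different phenol protecting groups and two deprotections. The substrate A6 itself needs a multi-step asymmetric synthesis.
- **Comparison:** The chosen strategy never exposes the C7 alcohol to acid. It sets each stereocentre by a separate, adjustable element (catalyst, equilibration, catalyst).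

**Alternative 3:** alkenyllithium opening of an epoxide.
- **Disconnection:** The C3–C4 bond is cut. The precursor is the ether A10, which links a (Z)-2-bromo-3-arylallyl group to a (2S,3S)-3-aryl-2,3-epoxypropyl group obtained by Sharpless epoxidation of a cinnamyl alcohol.
- **Forward key step:** tert-Butyllithium A11 exchanges the vinylic bromide. The alkenyllithium opens the epoxide at its non-benzylic carbon in a 5-exo mode, with inversion at C3 and retention at C7, and gives the benzylidene alcohol A12.
- **For:** It is convergent. C3 and C7 both derive from one catalytic asymmetric epoxidation and are transferred stereospecifically. On the C3/C7 pair it is stronger than the chosen route, which relies on an equilibration and a ketone reduction. The hydroxyl group of A12 could also direct the later hydrogenation of the alkene to the trans ring.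
- **Against:** An aryl epoxide bearing a para alkoxy group ionises very easily at its benzylic carbon, so A10 and its precursors are fragile towards acid, silica and Lewis-acidic lithium salts. Etherification of the epoxy alcohol under base invites Payne rearrangement. The electronically activated benzylic carbon competes as the site of attack (six-membered ring). The organolithium can also metallate the allylic and benzylic ether positions. The Z-bromoalkene needs its own stereocontrolled preparation.
- **Comparison:** The chosen strategy passes through robust esters and a ketone. The sensitive carbinol appears only in its last two steps.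

Key step: step 3

Assumption: the enantioface preference of a cationic iridium PHOX catalyst for the exocyclic Z-benzylidene 8 cannot be deduced from the structure alone; the (S)-ligand is written, and its antipode is to be used should it prove to deliver (4S)-9.

## Route

Step 1
Reactants: 1 4-iodo-2-methoxyphenol
Product: 2 1-(benzyloxy)-4-iodo-2-methoxybenzene
Conditions: BnBr, K2CO3, DMF, 20 °C
Reagents that add atoms: benzyl bromide, BrCc1ccccc1
Why: Williamson ether synthesis; the phenoxide is alkylated at oxygen by the benzylic bromide in an SN2 reaction, and the aryl iodide is inert.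

Step 2
Reactants: 3 diethyl malonate
Product: 4 diethyl methylenemalonate
Conditions: (CH2O)n, Cu(OAc)2 (cat.), KOAc (cat.), AcOH, 100 °C; distillation at reduced pressure, used at once
Reagents that add atoms: paraformaldehyde as source of formaldehyde, C=O
Why: Knoevenagel condensation (hydroxymethylation, then dehydration); oligomers formed by further Michael addition crack back to monomeric 4 on distillation, and 4 is used immediately because it polymerises on standing.

Step 3
Reactants: 5 propargyl alcohol; 4 diethyl methylenemalonate; 2 1-(benzyloxy)-4-iodo-2-methoxybenzene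
Product: 8 diethyl (Z)-4-[4-(benzyloxy)-3-methoxybenzylidene]dihydrofuran-3,3(2H)-dicarboxylate, via sodium prop-2-yn-1-olate 6 (not isolated), via sodium malonate enolate 7 (not isolated)
Conditions: 5, NaH, THF, 0 °C; 4 added slowly, −78 °C; then 2, PdCl2(PPh3)2 (5 mol %), n-BuLi (10 mol %), DMSO–THF, 20–50 °C
Reagents that add atoms: none
Why: Alkoxide 6 adds to the unhindered, doubly activated alkene of 4 (oxa-Michael addition), which forms O1–C2 and leaves malonate enolate 7 with its nucleophilic carbon five atoms from the alkyne. Oxidative addition of 2 to zerovalent palladium (PdCl2(PPh3)2 reduced by n-BuLi) gives ArPdI(PPh3)2 (divalent palladium), which binds the alkyne as a π-acid; 7 attacks the internal alkyne carbon on the face opposite palladium, and reductive elimination from the aryl(alkenyl)palladium joins the arene to C7'. The closest known reaction type is the three-component coupling of propargyl alkoxides, alkylidene malonates and aryl halides to 3-arylidene tetrahydrofurans, of which 4 is the parent acceptor. The oxolane closes in the 5-exo-dig mode (C3–C4); the tether length and the stabilised nucleophile exclude 6-endo-dig closure. No stereocentre is created; anti addition places the aryl group trans to C3 and cis to C5, which is the Z geometry of 8, and reductive elimination retains it. The step needs chemoselectivity in the order of events: 4 is added slowly at −78 °C to 6 so that free acceptor does not meet a large excess of enolate 7 (the start of oligomerisation), and 2 and the catalyst are introduced only afterwards. With PPh3 as ligand, direct arylation of a malonate enolate is slow, and the enolate (pKa of the malonate about 16 in DMSO) is too weak a base to deprotonate the terminal alkyne and divert it to alkynylation.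

Step 4
Reactants: 8 diethyl (Z)-4-[4-(benzyloxy)-3-methoxybenzylidene]dihydrofuran-3,3(2H)-dicarboxylate
Product: 9 diethyl (R)-4-[4-(benzyloxy)-3-methoxybenzyl]dihydrofuran-3,3(2H)-dicarboxylate
Conditions: H2 (50 bar), [Ir(cod)((S)-tBu-PHOX)][B(C6H3-3,5-(CF3)2)4] (2 mol %; (S)-tBu-PHOX = (S)-4-tert-butyl-2-[2-(diphenylphosphino)phenyl]-4,5-dihydrooxazole), CH2Cl2, 25 °C
Reagents that add atoms: none
Why: Asymmetric hydrogenation of a trisubstituted aryl alkene by a cationic iridium P,N-ligand complex, a catalyst class that needs no coordinating group on the substrate; 8 has no stereocentre and enantiotopic alkene faces, so C4 is set by the catalyst alone, which reads the contrast between the C(CO2Et)2 and OCH2 flanks and the aryl group. Benzyl ether, esters and arenes are inert to this homogeneous catalyst.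

Step 5
Reactants: 9 diethyl (R)-4-[4-(benzyloxy)-3-methoxybenzyl]dihydrofuran-3,3(2H)-dicarboxylate
Product: 11 ethyl (3R,4R)-4-[4-(benzyloxy)-3-methoxybenzyl]tetrahydrofuran-3-carboxylate, via cis ethyl ester 10 (not isolated)
Conditions: LiCl, H2O, DMSO, 155 °C; then NaOEt (0.2 equiv), EtOH, 50 °C
Reagents that add atoms: none
Why: Krapcho dealkoxycarbonylation: chloride dealkylates one ester, the carboxylate loses CO2, and the ester enolate is protonated mainly from the face away from the C4 substituent, which gives the cis ester 10. Ethoxide then equilibrates C3 through the enolate to the trans ester 11, so C3 is set under thermodynamic control by C4, which is not acidic and keeps its configuration; ring opening of the enolate by loss of O1 would be a retro-5-endo-trig process and is stereoelectronically disfavoured.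

Step 6
Reactants: 11 ethyl (3R,4R)-4-[4-(benzyloxy)-3-methoxybenzyl]tetrahydrofuran-3-carboxylate
Product: 12 (3R,4R)-4-[4-(benzyloxy)-3-methoxybenzyl]-N-methoxy-N-methyltetrahydrofuran-3-carboxamide
Conditions: MeNH(OMe)·HCl, i-PrMgCl, THF, −20 to 0 °C
Reagents that add atoms: N,O-dimethylhydroxylamine hydrochloride, Cl.CNOC
Why: Weinreb amide formation by aminolysis of the ester with the chloromagnesium amide generated in the flask; acyl substitution at low temperature outpaces enolisation of the ester, and the trans arrangement is in any case the thermodynamic one.

Step 7
Reactants: 12 (3R,4R)-4-[4-(benzyloxy)-3-methoxybenzyl]-N-methoxy-N-methyltetrahydrofuran-3-carboxamide; 2 1-(benzyloxy)-4-iodo-2-methoxybenzene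
Product: 14 [4-(benzyloxy)-3-methoxyphenyl]{(3R,4R)-4-[4-(benzyloxy)-3-methoxybenzyl]tetrahydrofuran-3-yl}methanone, via [4-(benzyloxy)-3-methoxyphenyl]lithium 13 (not isolated)
Conditions: 2, n-BuLi, THF, −78 °C; then 12, −78 to −40 °C; 1 M HCl quench, 0 °C
Reagents that add atoms: none
Why: Iodine–lithium exchange on 2 is fast at −78 °C, and aryllithium 13 adds only once to the Weinreb amide because the five-membered lithium chelate of the tetrahedral adduct persists until the acidic quench (Weinreb ketone synthesis). Using 2 a second time saves the preparation of another aryl halide.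

Step 8
Reactants: 14 [4-(benzyloxy)-3-methoxyphenyl]{(3R,4R)-4-[4-(benzyloxy)-3-methoxybenzyl]tetrahydrofuran-3-yl}methanone
Product: 15 (R)-[4-(benzyloxy)-3-methoxyphenyl]{(3R,4R)-4-[4-(benzyloxy)-3-methoxybenzyl]tetrahydrofuran-3-yl}methanol
Conditions: (S)-Me-CBS oxazaborolidine (0.5 equiv), BH3·SMe2, THF, −20 °C; MeOH quench
Reagents that add atoms: none
Why: Corey–Bakshi–Shibata reduction: the ketone oxygen binds the ring boron of the oxazaborolidine anti to the aryl group (the larger flank), and hydride is delivered within the complex from the nitrogen-bound borane. The (S)-catalyst gives the sense of (R)-1-arylethanols, which is (7R) here because the CIP order is O > aryl > C3 > H; C7 is set by the catalyst and the ring stereocentres are not touched.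

Step 9
Reactants: 15 (R)-[4-(benzyloxy)-3-methoxyphenyl]{(3R,4R)-4-[4-(benzyloxy)-3-methoxybenzyl]tetrahydrofuran-3-yl}methanol
Product: 16 4-{(R)-hydroxy[(3R,4R)-4-(4-hydroxy-3-methoxybenzyl)tetrahydrofuran-3-yl]methyl}-2-methoxyphenol
Conditions: H2 (1 atm), 10% Pd/C, EtOAc, 20 °C, stopped at full conversion
Reagents that add atoms: none
Why: Catalytic hydrogenolysis of two aryl benzyl ethers over Pd/C in a neutral aprotic solvent; aryl benzyl ethers are cleaved much faster than a benzylic C–OH bond as long as no acid is present, so the carbinol and all three stereocentres should be retained.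

## Compound list

1 | 4-iodo-2-methoxyphenol | COc1cc(I)ccc1O | starting material
2 | 1-(benzyloxy)-4-iodo-2-methoxybenzene | COc1cc(I)ccc1OCc1ccccc1 | intermediate
3 | diethyl malonate | CCOC(=O)CC(=O)OCC | starting material
4 | diethyl methylenemalonate | C=C(C(=O)OCC)C(=O)OCC | intermediate
5 | propargyl alcohol (prop-2-yn-1-ol) | C#CCO | starting material
6 | sodium prop-2-yn-1-olate | [Na+].[O-]CC#C | intermediate
7 | sodium enolate of diethyl 2-[(prop-2-yn-1-yloxy)methyl]malonate | [Na+].CCOC(=O)C(COCC#C)=C([O-])OCC | intermediate
8 | diethyl (Z)-4-[4-(benzyloxy)-3-methoxybenzylidene]dihydrofuran-3,3(2H)-dicarboxylate | COc1cc(/C=C2\COCC2(C(=O)OCC)C(=O)OCC)ccc1OCc1ccccc1 | intermediate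
9 | diethyl (R)-4-[4-(benzyloxy)-3-methoxybenzyl]dihydrofuran-3,3(2H)-dicarboxylate | COc1cc(C[C@H]2COCC2(C(=O)OCC)C(=O)OCC)ccc1OCc1ccccc1 | intermediate
10 | ethyl (3S,4R)-4-[4-(benzyloxy)-3-methoxybenzyl]tetrahydrofuran-3-carboxylate (cis) | COc1cc(C[C@H]2COC[C@H]2C(=O)OCC)ccc1OCc1ccccc1 | intermediate
11 | ethyl (3R,4R)-4-[4-(benzyloxy)-3-methoxybenzyl]tetrahydrofuran-3-carboxylate (trans) | COc1cc(C[C@H]2COC[C@@H]2C(=O)OCC)ccc1OCc1ccccc1 | intermediate
12 | (3R,4R)-4-[4-(benzyloxy)-3-methoxybenzyl]-N-methoxy-N-methyltetrahydrofuran-3-carboxamide | COc1cc(C[C@H]2COC[C@@H]2C(=O)N(C)OC)ccc1OCc1ccccc1 | intermediate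
13 | [4-(benzyloxy)-3-methoxyphenyl]lithium | [Li]c1ccc(OCc2ccccc2)c(OC)c1 | intermediate
14 | [4-(benzyloxy)-3-methoxyphenyl]{(3R,4R)-4-[4-(benzyloxy)-3-methoxybenzyl]tetrahydrofuran-3-yl}methanone | COc1cc(C[C@H]2COC[C@@H]2C(=O)c2ccc(OCc3ccccc3)c(OC)c2)ccc1OCc1ccccc1 | intermediate
15 | (R)-[4-(benzyloxy)-3-methoxyphenyl]{(3R,4R)-4-[4-(benzyloxy)-3-methoxybenzyl]tetrahydrofuran-3-yl}methanol | COc1cc(C[C@H]2COC[C@@H]2[C@@H](O)c2ccc(OCc3ccccc3)c(OC)c2)ccc1OCc1ccccc1 | intermediate
16 | 4-{(R)-hydroxy[(3R,4R)-4-(4-hydroxy-3-methoxybenzyl)tetrahydrofuran-3-yl]methyl}-2-methoxyphenol | COc1cc(C[C@H]2COC[C@@H]2[C@@H](O)c2ccc(O)c(OC)c2)ccc1O | target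

## Step count and least certain steps

Total: 9 steps. Longest linear sequence: 8 steps (1 → 2 → 8 → 9 → 11 → 12 → 14 → 15 → 16; the branch from 3 through 4 is equally long).

**Step 3 (key step).**
- **What may go wrong:** The most likely failure is anionic oligomerisation of 4, in which enolate 7 adds to a second molecule of the acceptor faster than alkoxide 6 does. Protonation of the alkenylpalladium intermediate would give a cyclised product without the arene. Copper-free alkynylation of the terminal alkyne by 2 is a third diversion.
- **Fallback:** This route avoids free 4 altogether and sets out from 5 and 3. Compound 5 is converted with paraformaldehyde and HCl gas (CH2Cl2, 0 °C) into 3-(chloromethoxy)prop-1-yne F1. F1 alkylates the sodium enolate of 3 (NaH, THF, 0 °C, 3 in excess to suppress double alkylation) to give diethyl 2-[(prop-2-yn-1-yloxy)methyl]malonate F2, the conjugate acid of 7. Deprotonation of F2 with KOt-Bu in DMSO in the presence of 2 and PdCl2(PPh3)2/n-BuLi then effects the two-component cyclisation–coupling and returns to the route at 8.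

**Step 4.**
- **What may go wrong:** Turnover may be slow at an alkene flanked by a quaternary carbon. Enantioface discrimination may be insufficient for a Z-configured exocyclic styrene. The double bond may migrate into the ring (towards C4=C5) before reduction, which would erode the selectivity.
- **Fallback:** From 8, hydrogenation with the achiral complex [Ir(cod)(PCy3)(py)]PF6 (H2, CH2Cl2), which leaves the benzyl ether intact, gives racemic diethyl 4-[4-(benzyloxy)-3-methoxybenzyl]dihydrofuran-3,3(2H)-dicarboxylate F3. The operations of step 5 convert it into racemic ethyl trans-4-[4-(benzyloxy)-3-methoxybenzyl]tetrahydrofuran-3-carboxylate F4. Preparative chromatography on a chiral stationary phase separates the enantiomers and returns to the route at 11.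

**Step 5.**
- **What may go wrong:** Equilibration of the ester may be incomplete or the equilibrium position insufficient, so that cis material is carried on. Prolonged heating with base could also open the ring by β-elimination.
- **Fallback:** From 10, the unequilibrated ester (10 together with 11) is taken through steps 6 and 7. These turn 10 into (3S,4R)-4-[4-(benzyloxy)-3-methoxybenzyl]-N-methoxy-N-methyltetrahydrofuran-3-carboxamide F5 and then into [4-(benzyloxy)-3-methoxyphenyl]{(3S,4R)-4-[4-(benzyloxy)-3-methoxybenzyl]tetrahydrofuran-3-yl}methanone F6. H-3 of this aryl ketone is far more acidic than that of an ester, and the aroyl group is bulkier, so DBU in CH2Cl2 at 20 °C should drive F6 to the trans ketone and return to the route at 14.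

**Step 8.**
- **What may go wrong:** Catalyst control may be eroded because the alkyl flank is α-branched. The intrinsic Felkin–Anh preference of the ketone, which is expected to be weak, may oppose the catalyst. Either would give a mixture of C7 epimers.
- **Fallback:** From 14, reduction under substrate control (LiBH(s-Bu)3, THF, −78 °C) gives 15 together with (S)-[4-(benzyloxy)-3-methoxyphenyl]{(3R,4R)-4-[4-(benzyloxy)-3-methoxybenzyl]tetrahydrofuran-3-yl}methanol F7. The two are diastereomers and separable on silica. F7 is inverted by Mitsunobu esterification (4-nitrobenzoic acid, PPh3, DIAD, THF, 0 °C) to (R)-[4-(benzyloxy)-3-methoxyphenyl]{(3R,4R)-4-[4-(benzyloxy)-3-methoxybenzyl]tetrahydrofuran-3-yl}methyl 4-nitrobenzoate F8. Methanolysis of F8 (K2CO3, MeOH) returns to the route at 15.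

**Step 9.**
- **What may go wrong:** Over-reduction is the concern. Once the para phenol is unmasked, the benzylic C7–O bond is activated, and traces of acid on the catalyst can cause its hydrogenolysis or epimerisation.
- **Fallback:** From 14, the hydrogenolysis is moved in front of the reduction, where no benzylic C–O single bond exists. H2, Pd/C, EtOAc gives (4-hydroxy-3-methoxyphenyl)[(3R,4R)-4-(4-hydroxy-3-methoxybenzyl)tetrahydrofuran-3-yl]methanone F9. Silylation (TBSCl, imidazole, DMF) gives {4-[(tert-butyldimethylsilyl)oxy]-3-methoxyphenyl}[(3R,4R)-4-{4-[(tert-butyldimethylsilyl)oxy]-3-methoxybenzyl}tetrahydrofuran-3-yl]methanone F10. The reduction of step 8 gives (R)-{4-[(tert-butyldimethylsilyl)oxy]-3-methoxyphenyl}[(3R,4R)-4-{4-[(tert-butyldimethylsilyl)oxy]-3-methoxybenzyl}tetrahydrofuran-3-yl]methanol F11. Bu4NF buffered with AcOH (THF, 0 °C) removes the two aryl silyl ethers without acid or hydrogen and returns to the route at 16.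

## Further compounds

F1 | step 3 | 3-(chloromethoxy)prop-1-yne | C#CCOCCl
F2 | step 3 | diethyl 2-[(prop-2-yn-1-yloxy)methyl]malonate | C#CCOCC(C(=O)OCC)C(=O)OCC
F3 | step 4 | racemic diethyl 4-[4-(benzyloxy)-3-methoxybenzyl]dihydrofuran-3,3(2H)-dicarboxylate (both enantiomers) | COc1cc(C[C@H]2COCC2(C(=O)OCC)C(=O)OCC)ccc1OCc1ccccc1.COc1cc(C[C@@H]2COCC2(C(=O)OCC)C(=O)OCC)ccc1OCc1ccccc1
F4 | step 4 | racemic ethyl trans-4-[4-(benzyloxy)-3-methoxybenzyl]tetrahydrofuran-3-carboxylate (both enantiomers) | COc1cc(C[C@H]2COC[C@@H]2C(=O)OCC)ccc1OCc1ccccc1.COc1cc(C[C@@H]2COC[C@H]2C(=O)OCC)ccc1OCc1ccccc1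
F5 | step 5 | (3S,4R)-4-[4-(benzyloxy)-3-methoxybenzyl]-N-methoxy-N-methyltetrahydrofuran-3-carboxamide | COc1cc(C[C@H]2COC[C@H]2C(=O)N(C)OC)ccc1OCc1ccccc1
F6 | step 5 | [4-(benzyloxy)-3-methoxyphenyl]{(3S,4R)-4-[4-(benzyloxy)-3-methoxybenzyl]tetrahydrofuran-3-yl}methanone | COc1cc(C[C@H]2COC[C@H]2C(=O)c2ccc(OCc3ccccc3)c(OC)c2)ccc1OCc1ccccc1
F7 | step 8 | (S)-[4-(benzyloxy)-3-methoxyphenyl]{(3R,4R)-4-[4-(benzyloxy)-3-methoxybenzyl]tetrahydrofuran-3-yl}methanol | COc1cc(C[C@H]2COC[C@@H]2[C@H](O)c2ccc(OCc3ccccc3)c(OC)c2)ccc1OCc1ccccc1
F8 | step 8 | (R)-[4-(benzyloxy)-3-methoxyphenyl]{(3R,4R)-4-[4-(benzyloxy)-3-methoxybenzyl]tetrahydrofuran-3-yl}methyl 4-nitrobenzoate | COc1cc(C[C@H]2COC[C@@H]2[C@@H](OC(=O)c2ccc(cc2)[N+](=O)[O-])c2ccc(OCc3ccccc3)c(OC)c2)ccc1OCc1ccccc1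
F9 | step 9 | (4-hydroxy-3-methoxyphenyl)[(3R,4R)-4-(4-hydroxy-3-methoxybenzyl)tetrahydrofuran-3-yl]methanone | COc1cc(C[C@H]2COC[C@@H]2C(=O)c2ccc(O)c(OC)c2)ccc1O
F10 | step 9 | {4-[(tert-butyldimethylsilyl)oxy]-3-methoxyphenyl}[(3R,4R)-4-{4-[(tert-butyldimethylsilyl)oxy]-3-methoxybenzyl}tetrahydrofuran-3-yl]methanone | COc1cc(C[C@H]2COC[C@@H]2C(=O)c2ccc(O[Si](C)(C)C(C)(C)C)c(OC)c2)ccc1O[Si](C)(C)C(C)(C)C
F11 | step 9 | (R)-{4-[(tert-butyldimethylsilyl)oxy]-3-methoxyphenyl}[(3R,4R)-4-{4-[(tert-butyldimethylsilyl)oxy]-3-methoxybenzyl}tetrahydrofuran-3-yl]methanol | COc1cc(C[C@H]2COC[C@@H]2[C@@H](O)c2ccc(O[Si](C)(C)C(C)(C)C)c(OC)c2)ccc1O[Si](C)(C)C(C)(C)C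
A1 | alternative 1 | spirocyclic 6-[4-(benzyloxy)-3-methoxyphenyl]-1,3-dioxin-4-one with the acetal carbon from menthone | COc1cc(C2=CC(=O)OC3(CC(C)CCC3C(C)C)O2)ccc1OCc1ccccc1
A2 | alternative 1 | menthone, trans-2-isopropyl-5-methylcyclohexanone (one enantiomer; the structures of A1, A2 and A4 do not show its hand) | O=C1CC(C)CCC1C(C)C
A3 | alternative 1 | 2,5-dihydrofuran | C1=CCOC1
A4 | alternative 1 | cis-fused cyclobutane photoadduct of A1 and A3 (oxolane, cyclobutane and spiro-dioxanone rings) | COc1cc([C@@]23OC4(CC(C)CCC4C(C)C)OC(=O)[C@@H]2[C@H]2COC[C@@H]32)ccc1OCc1ccccc1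
A5 | alternative 1 | 2-[(3R,4S)-4-[4-(benzyloxy)-3-methoxybenzoyl]tetrahydrofuran-3-yl]acetic acid (cis) | OC(=O)C[C@H]1COC[C@H]1C(=O)c1ccc(OCc2ccccc2)c(OC)c1
A6 | alternative 2 | 4-[(2R,3E)-4-[4-(benzyloxy)-3-methoxyphenyl]-2-(hydroxymethyl)but-3-en-1-yl]-2-methoxyphenyl methanesulfonate | COc1cc(C[C@H](/C=C/c2ccc(OCc3ccccc3)c(OC)c2)CO)ccc1OS(C)(=O)=O
A7 | alternative 2 | formaldehyde | C=O
A8 | alternative 2 | trifluoroacetic acid | OC(=O)C(F)(F)F
A9 | alternative 2 | target skeleton with all three stereocentres as in 16, carrying a benzyl ether on the carbinol-side arene and a mesylate on the benzyl-side arene | COc1cc(C[C@H]2COC[C@@H]2[C@@H](O)c2ccc(OCc3ccccc3)c(OC)c2)ccc1OS(C)(=O)=O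
A10 | alternative 3 | (2S,3S)-3-[4-(benzyloxy)-3-methoxyphenyl]-2-({[(2Z)-3-[4-(benzyloxy)-3-methoxyphenyl]-2-bromoprop-2-en-1-yl]oxy}methyl)oxirane | COc1cc(/C=C(\Br)COC[C@@H]2O[C@H]2c2ccc(OCc3ccccc3)c(OC)c2)ccc1OCc1ccccc1
A11 | alternative 3 | tert-butyllithium | [Li]C(C)(C)C
A12 | alternative 3 | (R)-[(3R,4E)-4-[4-(benzyloxy)-3-methoxybenzylidene]tetrahydrofuran-3-yl][4-(benzyloxy)-3-methoxyphenyl]methanol | COc1cc(/C=C2/COC[C@@H]2[C@@H](O)c2ccc(OCc3ccccc3)c(OC)c2)ccc1OCc1ccccc1
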